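The plan rests on closing ring B (C9, C10, C11, C12, Ob) at the ring-fusion bond C9–C10. Both carbons carry oxygen (Ob on C9, Oa on C10) and are therefore both acceptor sites, so the bond is made by inverting the polarity of C10. A chiral triazolylidene turns the C10 aldehyde of an open-chain (E)-β-alkoxyacrylate, which already holds the C12 ether and the C13 bromide, into an acyl anion equivalent that adds to C9. This single operation gives ring B, the C9 stereocentre, the C10 ketone and the C8–C7 ester arm. Reduction, lactonisation, coupling with a C1–C6 zinc reagent and a transposing bromination at C8 complete ring A.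

Key step: step 7

Numbering: the chain runs from C1 (alkyne CH) to C15 (methyl). Oa links C7 and C10 (ring A: Oa, C7, C8, C9, C10). Ob links C9 and C12 (ring B).

Target check:
- Descriptors are 3Z, 6Z, 8S, 9R, 10S, 12R, 13S.
- Rings A and B are cis-fused.
- The C8 bromine lies on the convex face, trans to Ob.
- The C12 arm is trans to C8 across Ob.
- C12–O and C13–Br are anti.

Assumption: the sense of induction of (R)-TRIP (Re face of the α-bromo aldehyde) and of the triazolium antipode (Re face of C9) is extrapolated from simpler substrates; if a first small run shows the opposite sense, the commercial mirror-image catalyst is used and nothing else changes.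

Design remarks:
- But-3-yn-1-ol supplies only C3–C6, so C1–C2 come from trimethylsilylacetylene.
- The C12 centre is treated as working against the required trans-2,5 relation, not as supporting it.
- The aldehyde of the Stetter substrate is released last and under neutral conditions. It then meets a preformed carbene that is free of amine.
- C6 carries no electrofuge. A primary zinc reagent keeps the coupling conventional, and the direction of proton loss in the last step is secured by the shape of the bicycle.

Step 1
Reactants: 1 L-2-aminobutyric acid [(S)-2-aminobutanoic acid]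
Product: 2 (S)-2-bromobutanoic acid
Conditions: NaNO2, 48% aq HBr, −5 → 0 °C
Reagents that add atoms: hydrogen bromide, Br
Why: Diazotisation of an α-amino acid in bromide medium replaces N by Br with overall retention (two inversions through carboxylate participation), so the (S) centre of 1 becomes C13 (S) of the target.

Step 2
Reactants: 2 (S)-2-bromobutanoic acid
Product: 3 (S)-2-bromobutan-1-ol
Conditions: BH3·THF, THF, 0 → 23 °C; then H2O
Reagents that add atoms: none
Why: Borane reduces the carboxylic acid chemoselectively and under non-basic conditions, so neither the C–Br bond nor C13 is touched.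

Step 3
Reactants: 3 (S)-2-bromobutan-1-ol
Product: 4 (S)-2-bromobutanal (kept in solution, used at once)
Conditions: Dess–Martin periodinane, CH2Cl2, 0 °C; short silica plug, solvent exchanged for toluene below 0 °C
Reagents that add atoms: none
Why: The Dess–Martin oxidation is neutral to weakly acidic and fast at 0 °C, which gives the enolisable α-bromo aldehyde little chance to racemise at C13 before it is consumed.

Step 4
Reactants: 4 (S)-2-bromobutanal; 5 allylboronic acid pinacol ester
Product: 7 (4R,5S)-5-bromohept-1-en-4-ol, via pinacol borate ester 6 (not isolated)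
Conditions: (R)-TRIP (5 mol %), 4 Å MS, toluene, −30 °C; then H2O
Reagents that add atoms: none
Why: Chiral phosphoric acid catalysed allylboration through a closed chair transition state delivers allyl to the Re face of 4 and sets C12 (R); the Cornforth preference of an α-bromo aldehyde for the anti bromohydrin points the same way, and any (R)-4 from partial racemisation is diverted into a separable syn diastereomer.

Step 5
Reactants: 7 (4R,5S)-5-bromohept-1-en-4-ol; 8 methyl propiolate
Product: 9 methyl (E)-3-{[(4R,5S)-5-bromohept-1-en-4-yl]oxy}acrylate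
Conditions: N-methylmorpholine, CH2Cl2, 0 → 23 °C
Reagents that add atoms: none
Why: Amine-catalysed oxa-Michael addition of an alcohol to a propiolate gives the (E)-β-alkoxyacrylate under thermodynamic control, and the weakly basic amine should not convert the bromohydrin into an epoxide.

Step 6
Reactants: 9 methyl (E)-3-{[(4R,5S)-5-bromohept-1-en-4-yl]oxy}acrylate
Product: 10 methyl (E)-3-{[(3R,4S)-4-bromo-1-oxohexan-3-yl]oxy}acrylate
Conditions: O3, CH2Cl2, −78 °C, Sudan Red 7B end point; then Me2S, −78 → 23 °C; rapid filtration, azeotroped with toluene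
Reagents that add atoms: ozone, [O-][O+]=O
Why: Ozonolysis with an indicator dye cleaves the unpolarised terminal alkene before the ester-deactivated alkoxyacrylate, and the neutral reductive work-up spares a β-alkoxy aldehyde that would eliminate on contact with base.

Step 7
Reactants: 10 methyl (E)-3-{[(3R,4S)-4-bromo-1-oxohexan-3-yl]oxy}acrylate
Product: 11 methyl 2-{(2S,5R)-5-[(S)-1-bromopropyl]-3-oxotetrahydrofuran-2-yl}acetate (trans-2,5)
Conditions: aminoindanol-derived N-C6F5 triazolium BF4 (20 mol %, antipode that attacks the Re face of C9), KHMDS (18 mol %), toluene, 23 °C; volatiles (HMDS) removed in vacuo, fresh toluene; 10 added slowly at 0 °C (0.02 M), then 23 °C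
Reagents that add atoms: none
Why: The carbene adds to the C10 aldehyde and a proton shift gives the Breslow enaminol, whose now nucleophilic C10 adds to C9 of the tethered acrylate; protonation of the C8 ester enolate and loss of the carbene restore the C10 carbonyl. This is the asymmetric intramolecular Stetter reaction, known for aldehydes linked through oxygen to enoates and for β-oxygenated acceptors that deliver furan-3-ones. Ring B (C9, C10, C11, C12, Ob) closes in the 5-exo-trig mode. C9 is set by the catalyst, which must deliver C10 to the Re face of C9 so that the C8 arm ends up trans to the C12 arm across Ob; substrate-controlled closures of this bond type (acyl radical additions) prefer the cis-2,5 product, so the resident C12 centre is counted as an opponent that the catalyst has to override. The step needs conjugate addition to outrun E1cB loss of the alkoxyacrylate from C12, which is served by the short three-atom tether, the single (E) geometry of the acceptor and the absence of any base other than the carbene. The trans relation of the two arms also keeps the transient C8 enolate away from the C13 bromide, and removal of HMDS limits later epimerisation of the acidic C9–H.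

Step 8
Reactants: 11 methyl 2-{(2S,5R)-5-[(S)-1-bromopropyl]-3-oxotetrahydrofuran-2-yl}acetate
Product: 13 (3aS,5R,6aS)-5-[(S)-1-bromopropyl]tetrahydrofuro[3,2-b]furan-2(3H)-one, via hydroxy ester 12 (not isolated)
Conditions: L-Selectride (1.05 equiv), THF, −78 °C; AcOH quench at −78 °C, then 23 °C
Reagents that add atoms: none
Why: The bulky borohydride attacks the C10 ketone from the face opposite the adjacent C9 arm and sets C10 (S) with its oxygen cis to that arm, so the alkoxide closes ring A by 5-exo-trig lactonisation, whereas any trans alcohol cannot cyclise and is removed by chromatography.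

Step 9
Reactants: 13 (3aS,5R,6aS)-5-[(S)-1-bromopropyl]tetrahydrofuro[3,2-b]furan-2(3H)-one
Product: 14 (3aS,5R,6aS)-5-[(S)-1-bromopropyl]-3a,5,6,6a-tetrahydrofuro[3,2-b]furan-2-yl diphenyl phosphate
Conditions: (PhO)2P(O)Cl, DMPU, THF, −78 °C, KHMDS added dropwise (internal trap); Et3N-buffered work-up, used promptly
Reagents that add atoms: diphenyl chlorophosphate, O=P(Cl)(Oc1ccccc1)Oc1ccccc1
Why: O-Phosphorylation of the lactone potassium enolate (ketene acetal phosphate formation) is run with the chlorophosphate already present, so trapping at −78 °C should be faster than expulsion of Ob from C9, and no stereocentre is touched.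

Step 10
Reactants: 15 but-3-yn-1-ol
Product: 16 4-iodobut-3-yn-1-ol
Conditions: NIS, AgNO3 (10 mol %), acetone, 23 °C, dark
Reagents that add atoms: N-iodosuccinimide, O=C1CCC(=O)N1I
Why: Silver-catalysed electrophilic iodination of the terminal alkyne C–H is selective and leaves the primary alcohol free.

Step 11
Reactants: 16 4-iodobut-3-yn-1-ol
Product: 17 (Z)-4-iodobut-3-en-1-ol
Conditions: 2-nitrobenzenesulfonohydrazide, Et3N, THF/i-PrOH, 23 °C
Reagents that add atoms: none
Why: Diimide transfers two hydrogens in a concerted syn fashion, which turns the 1-iodoalkyne into the (Z)-vinyl iodide (future C3=C4) without hydrogenolysis of the C–I bond.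

Step 12
Reactants: 17 (Z)-4-iodobut-3-en-1-ol; 18 trimethylsilylacetylene
Product: 19 (Z)-6-(trimethylsilyl)hex-3-en-5-yn-1-ol
Conditions: PdCl2(PPh3)2 (2 mol %), CuI (4 mol %), Et3N, THF, 23 °C
Reagents that add atoms: none
Why: The Sonogashira coupling proceeds with retention of alkene geometry and adds C1–C2 as a silyl-capped alkyne.

Step 13
Reactants: 19 (Z)-6-(trimethylsilyl)hex-3-en-5-yn-1-ol
Product: 20 (Z)-(6-iodohex-3-en-1-yn-1-yl)trimethylsilane
Conditions: I2, PPh3, imidazole, CH2Cl2, 0 °C
Reagents that add atoms: iodine, II
Why: Appel-type iodination is an SN2 displacement at the primary C6 carbinol under near-neutral conditions that leave the (Z)-enyne untouched.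

Step 14
Reactants: 14 ketene acetal diphenyl phosphate; 20 (Z)-(6-iodohex-3-en-1-yn-1-yl)trimethylsilane
Product: 22 (3aS,5R,6aS)-5-[(S)-1-bromopropyl]-2-[(Z)-6-(trimethylsilyl)hex-3-en-5-yn-1-yl]-3a,5,6,6a-tetrahydrofuro[3,2-b]furan, via organozinc iodide 21 (not isolated)
Conditions: 20, activated Zn dust, LiCl, THF, 23–40 °C; supernatant transferred to 14, PdCl2(dppf) (5 mol %), THF, 23 → 40 °C; Et3N-deactivated silica
Reagents that add atoms: none
Why: Negishi coupling: zinc inserts into the primary C6–I bond, Pd(0) inserts into the C7–O bond of the ketene acetal phosphate, and the bidentate ligand favours reductive elimination over β-hydride loss, while decanting from excess zinc protects the β-bromo ether and the unactivated secondary C13 bromide is inert to Pd(0).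

Step 15
Reactants: 22 silyl-capped bicyclic enol ether
Product: 23 (3aS,5R,6aS)-5-[(S)-1-bromopropyl]-2-[(Z)-hex-3-en-5-yn-1-yl]-3a,5,6,6a-tetrahydrofuro[3,2-b]furan
Conditions: K2CO3 (0.2 equiv), MeOH, 0 °C
Reagents that add atoms: none
Why: Carbonate-catalysed methanolysis cleaves only the alkynyl C–Si bond, and the basic medium suits the acid-labile cyclic enol ether.

Step 16
Reactants: 23 (3aS,5R,6aS)-5-[(S)-1-bromopropyl]-2-[(Z)-hex-3-en-5-yn-1-yl]-3a,5,6,6a-tetrahydrofuro[3,2-b]furan
Product: 24 (2Z,3S,3aR,5R,6aS)-3-bromo-5-[(S)-1-bromopropyl]-2-[(Z)-hex-3-en-5-yn-1-ylidene]hexahydrofuro[3,2-b]furan (target)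
Conditions: NBS (1.0 equiv), 2,6-di-tert-butyl-4-methylpyridine (0.2 equiv), CH2Cl2, −78 → −40 °C, dark; Et3N-deactivated silica
Reagents that add atoms: N-bromosuccinimide, O=C1CCC(=O)N1Br
Why: Ionic allylic bromination of a ketone-derived enol ether (the reaction that turns 2-methoxypropene into 2-methoxyallyl bromide): Br+ adds to the nucleophilic C8 from the convex face, anti to ring B, which sets C8 (S) trans to Ob, and the succinimide anion then removes an exposed C6 proton rather than the concave-face C8–H, the C5 chain turning toward Oa to avoid the C8 bromide so that the (6Z) enol ether results.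

Compound list
1 | L-2-aminobutyric acid | CC[C@H](N)C(=O)O | starting material
2 | (S)-2-bromobutanoic acid | CC[C@H](Br)C(=O)O | intermediate
3 | (S)-2-bromobutan-1-ol | CC[C@H](Br)CO | intermediate
4 | (S)-2-bromobutanal | CC[C@H](Br)C=O | intermediate
5 | allylboronic acid pinacol ester | C=CCB1OC(C)(C)C(C)(C)O1 | starting material
6 | pinacol borate ester of 7 | C=CC[C@H]([C@@H](Br)CC)OB1OC(C)(C)C(C)(C)O1 | intermediate
7 | (4R,5S)-5-bromohept-1-en-4-ol | C=CC[C@H]([C@@H](Br)CC)O | intermediate
8 | methyl propiolate | C#CC(=O)OC | starting material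
9 | methyl (E)-3-{[(4R,5S)-5-bromohept-1-en-4-yl]oxy}acrylate | C=CC[C@H]([C@@H](Br)CC)O/C=C/C(=O)OC | intermediate
10 | methyl (E)-3-{[(3R,4S)-4-bromo-1-oxohexan-3-yl]oxy}acrylate | O=CC[C@H]([C@@H](Br)CC)O/C=C/C(=O)OC | intermediate
11 | methyl 2-{(2S,5R)-5-[(S)-1-bromopropyl]-3-oxotetrahydrofuran-2-yl}acetate | O=C1C[C@H]([C@@H](Br)CC)O[C@H]1CC(=O)OC | intermediate
12 | methyl 2-{(2S,3S,5R)-5-[(S)-1-bromopropyl]-3-hydroxytetrahydrofuran-2-yl}acetate | O[C@H]1C[C@H]([C@@H](Br)CC)O[C@H]1CC(=O)OC | intermediate
13 | (3aS,5R,6aS)-5-[(S)-1-bromopropyl]tetrahydrofuro[3,2-b]furan-2(3H)-one | O=C1O[C@H]2C[C@H]([C@@H](Br)CC)O[C@H]2C1 | intermediate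
14 | (3aS,5R,6aS)-5-[(S)-1-bromopropyl]-3a,5,6,6a-tetrahydrofuro[3,2-b]furan-2-yl diphenyl phosphate | C1(OP(=O)(Oc3ccccc3)Oc4ccccc4)O[C@H]2C[C@H]([C@@H](Br)CC)O[C@H]2C=1 | intermediate
15 | but-3-yn-1-ol | C#CCCO | starting material
16 | 4-iodobut-3-yn-1-ol | IC#CCCO | intermediate
17 | (Z)-4-iodobut-3-en-1-ol | I/C=C\CCO | intermediate
18 | trimethylsilylacetylene | C#C[Si](C)(C)C | starting material
19 | (Z)-6-(trimethylsilyl)hex-3-en-5-yn-1-ol | C[Si](C)(C)C#C/C=C\CCO | intermediate
20 | (Z)-(6-iodohex-3-en-1-yn-1-yl)trimethylsilane | C[Si](C)(C)C#C/C=C\CCI | intermediate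
21 | (Z)-[6-(trimethylsilyl)hex-3-en-5-yn-1-yl]zinc iodide | C[Si](C)(C)C#C/C=C\CC[Zn]I | intermediate
22 | (3aS,5R,6aS)-5-[(S)-1-bromopropyl]-2-[(Z)-6-(trimethylsilyl)hex-3-en-5-yn-1-yl]-3a,5,6,6a-tetrahydrofuro[3,2-b]furan | C[Si](C)(C)C#C/C=C\CCC1O[C@H]2C[C@H]([C@@H](Br)CC)O[C@H]2C=1 | intermediate
23 | (3aS,5R,6aS)-5-[(S)-1-bromopropyl]-2-[(Z)-hex-3-en-5-yn-1-yl]-3a,5,6,6a-tetrahydrofuro[3,2-b]furan | C#C/C=C\CCC1O[C@H]2C[C@H]([C@@H](Br)CC)O[C@H]2C=1 | intermediate
24 | (2Z,3S,3aR,5R,6aS)-3-bromo-5-[(S)-1-bromopropyl]-2-[(Z)-hex-3-en-5-yn-1-ylidene]hexahydrofuro[3,2-b]furan | C#C/C=C\C/C=C1\O[C@H]2C[C@H]([C@@H](Br)CC)O[C@H]2[C@@H]1Br | target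

Total step count: 16. Longest linear sequence: 12 (steps 1–9 and 14–16). Steps 10–13 form the convergent C1–C6 branch.

Steps most likely to fail

**Step 7.** Two processes threaten it.
- E1cB loss of the alkoxyacrylate from the β-alkoxy aldehyde may be faster than formation of the Breslow intermediate. The acidic enol set free would then protonate and silence the carbene.
- Facial selectivity at C9 may erode because the catalyst has to work against the cis-2,5 preference imposed by C12.

The fallback gives up the C9–C10 closure, sets out from 4 and comes back at 13. A BF3·OEt2-mediated Mukaiyama aldol addition of commercial 2-(trimethylsiloxy)buta-1,3-diene to 4 (CH2Cl2, −78 °C) should give (5R,6S)-6-bromo-5-hydroxyoct-1-en-3-one F1. This addition is anti-selective by the polar Felkin–Anh/Cornforth model. Narasaka–Prasad reduction (Et2BOMe, NaBH4, THF/MeOH, −78 °C) should then give the syn diol (3S,5R,6S)-6-bromooct-1-ene-3,5-diol F2. Pd(II)-catalysed oxycarbonylative double cyclisation (PdCl2 cat., CuCl2, NaOAc, AcOH, CO 1 atm, 23 °C) forms Ob–C9, C8–C7 (C7 from CO) and the lactone in one operation. The obligatory cis fusion fixes C9 from C10, so the product is 13.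

**Step 16.** The bromo-oxocarbenium ion may lose the C8 proton instead of a C6 proton, may be captured by succinimide, or may give an eroded alkene geometry.

The fallback separates addition from elimination, sets out from 23 and comes back at 24. NBS in MeOH/CH2Cl2 at −78 °C should add Br (convex face) and methoxide across C7=C8. The product is the bromo ketal (3S,3aR,5R,6aS)-3-bromo-5-[(S)-1-bromopropyl]-2-[(Z)-hex-3-en-5-yn-1-yl]-2-methoxyhexahydrofuro[3,2-b]furan F3, whose C7 epimers are immaterial. TMSOTf with excess i-Pr2NEt (CH2Cl2, −20 °C) then removes methanol. The hindered amine takes the accessible C6 proton, which is the known course by which α-bromo ketals give 2-alkoxyallyl bromides, and 24 results.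

**Step 9.** The lactone enolate may expel Ob from C9, opening ring B to a butenolide. The five-membered ketene acetal phosphate may also decompose toward a furan before it can be coupled.

The fallback avoids both the enolate and palladium by using the C1–C6 iodide as the electrophile. It sets out from 13 and comes back at 22. DIBAL-H (CH2Cl2, −78 °C) should give the lactol (3aS,5R,6aS)-5-[(S)-1-bromopropyl]hexahydrofuro[3,2-b]furan-2-ol F4. Benzenesulfinic acid and CaCl2 (CH2Cl2, 23 °C) convert it into the anomeric sulfone (3aS,5R,6aS)-5-[(S)-1-bromopropyl]-2-(phenylsulfonyl)hexahydrofuro[3,2-b]furan F5. Deprotonation at C7 (LDA, THF/DMPU, −78 °C) leaves no leaving group β to the carbanion. Alkylation with 20 then gives the C7-alkylated sulfone F6. On warming, or with MgBr2·OEt2/Et3N, F6 loses benzenesulfinic acid toward C8 and delivers 22.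

Further compounds
F1 | step 7 | (5R,6S)-6-bromo-5-hydroxyoct-1-en-3-one | C=CC(=O)C[C@H]([C@@H](Br)CC)O
F2 | step 7 | (3S,5R,6S)-6-bromooct-1-ene-3,5-diol | C=C[C@@H](O)C[C@H]([C@@H](Br)CC)O
F3 | step 16 | (3S,3aR,5R,6aS)-3-bromo-5-[(S)-1-bromopropyl]-2-[(Z)-hex-3-en-5-yn-1-yl]-2-methoxyhexahydrofuro[3,2-b]furan | C#C/C=C\CCC1(OC)O[C@H]2C[C@H]([C@@H](Br)CC)O[C@H]2[C@@H]1Br
F4 | step 9 | (3aS,5R,6aS)-5-[(S)-1-bromopropyl]hexahydrofuro[3,2-b]furan-2-ol | OC1O[C@H]2C[C@H]([C@@H](Br)CC)O[C@H]2C1
F5 | step 9 | (3aS,5R,6aS)-5-[(S)-1-bromopropyl]-2-(phenylsulfonyl)hexahydrofuro[3,2-b]furan | O=S(=O)(c3ccccc3)C1O[C@H]2C[C@H]([C@@H](Br)CC)O[C@H]2C1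
F6 | step 9 | (3aS,5R,6aS)-5-[(S)-1-bromopropyl]-2-(phenylsulfonyl)-2-[(Z)-6-(trimethylsilyl)hex-3-en-5-yn-1-yl]hexahydrofuro[3,2-b]furan | C[Si](C)(C)C#C/C=C\CCC1(S(=O)(=O)c3ccccc3)O[C@H]2C[C@H]([C@@H](Br)CC)O[C@H]2C1
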